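Rings: A = the benzoic acid ring (C1–C7, O4), B = the middle galloyl (C1'–C7', O4'), C = the terminal galloyl (C7''). Enabling feature: C7' sits on C1' of ring B, para to O4' and flanked only by the unsubstituted C2'/C6', and rings A and B are each symmetric, so a single 4-iodo-2,6-dioxygenated phenol with one free hydroxyl can serve for both rings.
Retrosynthesis: the eight O–benzyl bonds are cut first; then C1'–C7' and C7'–O4 together (ring C–B aryl iodide + CO + ring A phenol); then C7''–O4' (acyl chloride + iodophenol) and, for ring A, C1–C7 and C7–O(benzyl) (same iodophenol + CO + benzyl alcohol); the phenol oxygen goes back to the C–Br bond of 2-bromoresorcinol.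
Forward: 2-bromoresorcinol → dibenzyl ether (two equivalents of benzyl bromide) → phenol (Br/Li exchange, borate, peroxide) → para-iodophenol; one portion is benzyloxycarbonylated to the ring A phenol, a second is acylated with tri-O-benzylgalloyl chloride to the ring C–B iodide; the two are joined with CO; hydrogenolysis finishes the route.
No ring is formed (all three benzene rings are bought) and the target has no stereocentre, so no stereochemistry has to be set.

Key step: step 6

Assumption: 3,4,5-tris(benzyloxy)benzoic acid and 2-bromoresorcinol are bought; the acid is otherwise two routine steps from gallic acid (perbenzylation, saponification).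

Step 1
Reactants: 1 2-bromoresorcinol; 2 benzyl bromide (2.2 equiv. in total)
Product: 3 1,3-bis(benzyloxy)-2-bromobenzene
Conditions: BnBr (2.2 equiv.), K2CO3 (3 equiv.), DMF, 60 °C
Reagents that add atoms: benzyl bromide 2 (the second equivalent), BrCc1ccccc1
Why: Twofold Williamson ether synthesis, in which each of the two phenoxides formed by K2CO3 in DMF should displace bromide from one molecule of the unhindered benzylic electrophile by SN2 while the aryl bromide is inert.

Step 2
Reactants: 3 1,3-bis(benzyloxy)-2-bromobenzene
Product: 6 2,6-bis(benzyloxy)phenol, via 2,6-bis(benzyloxy)phenyllithium 4 (not isolated), via lithium [2,6-bis(benzyloxy)phenyl]trimethoxyborate 5 (not isolated)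
Conditions: n-C4H9Li, THF, −78 °C; B(OMe)3, −78 → 0 °C; then AcOH, 30% aq. H2O2, 0 °C → rt
Reagents that add atoms: hydrogen peroxide, OO
Why: Bromine–lithium exchange at −78 °C should outrun deprotonation of the benzylic CH2 groups, the aryllithium is trapped as the borate, and boronate oxidation (1,2-aryl shift from boron to oxygen) places the hydroxyl exactly on the carbon that carried bromine.

Step 3
Reactants: 6 2,6-bis(benzyloxy)phenol
Product: 7 2,6-bis(benzyloxy)-4-iodophenol
Conditions: I2, NaHCO3, THF/H2O, 0 °C, dark
Reagents that add atoms: iodine, II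
Why: Electrophilic aromatic iodination of a phenol under bicarbonate buffering, where both ortho positions are blocked by benzyloxy groups, so the only carbon conjugated with the phenoxide oxygen is C4 and the weak electrophile should leave the ether-activated C3/C5 untouched.

Step 4
Reactants: 7 2,6-bis(benzyloxy)-4-iodophenol; 8 carbon monoxide; 9 benzyl alcohol (10 equiv.)
Product: 10 benzyl 3,5-bis(benzyloxy)-4-hydroxybenzoate
Conditions: Pd(OAc)2 (2 mol %), Xantphos (3 mol %), Et3N, CO (1 atm), toluene, 80 °C
Reagents that add atoms: none
Why: Palladium-catalysed alkoxycarbonylation of an aryl iodide (Heck carbonylation): oxidative addition of C–I to zerovalent palladium, CO insertion and alcoholysis of the aroyl palladium by the primary alcohol in large excess, which should outcompete the di-ortho-substituted phenol so that the hydroxyl needs no protection.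

Step 5
Reactants: 11 3,4,5-tris(benzyloxy)benzoic acid; 7 2,6-bis(benzyloxy)-4-iodophenol
Product: 13 2,6-bis(benzyloxy)-4-iodophenyl 3,4,5-tris(benzyloxy)benzoate, via 3,4,5-tris(benzyloxy)benzoyl chloride 12 (not isolated)
Conditions: (COCl)2, DMF (cat.), CH2Cl2, 0 °C → rt, evaporate; then 7, Et3N, DMAP (cat.), CH2Cl2, 0 °C → rt
Reagents that add atoms: none
Why: Acid chloride formation under Vilsmeier-type catalysis followed by DMAP-catalysed O-acylation, a combination strong enough for the hindered 2,6-disubstituted phenol, while the aryl iodide and benzyl ethers are inert.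

Step 6
Reactants: 13 2,6-bis(benzyloxy)-4-iodophenyl 3,4,5-tris(benzyloxy)benzoate; 8 carbon monoxide; 10 benzyl 3,5-bis(benzyloxy)-4-hydroxybenzoate (1.2 equiv.)
Product: 14 benzyl 3,5-bis(benzyloxy)-4-({3,5-bis(benzyloxy)-4-[(3,4,5-tris(benzyloxy)benzoyl)oxy]benzoyl}oxy)benzoate
Conditions: Pd(OAc)2 (5 mol %), Xantphos (7.5 mol %), Et3N (2.5 equiv.), CO (1 atm), dry toluene, 80 °C
Reagents that add atoms: none
Why: Pd(OAc)2 is reduced in the flask to a zerovalent palladium–Xantphos complex that inserts into the C1'–I bond of 13; CO insertion gives the aroyl palladium iodide, the phenoxide of 10 (formed with Et3N) replaces iodide on palladium, and C–O reductive elimination, favoured by the wide bite angle of Xantphos, forms C7'–O4 and returns the catalyst. The closest known reaction type is the palladium-catalysed aryloxycarbonylation of aryl iodides with phenols and carbon monoxide, run here between two molecules, so no ring is closed and no stereocentre is created. The selectivity needed is chemoselectivity: the phenoxide must capture the aroyl palladium faster than it attacks the diaryl ester already present or the one being formed. The substrate secures this because C1' is flanked only by hydrogens, so oxidative addition and CO insertion should be fast, whereas each ester oxygen (O4', then O4) is flanked by two benzyloxy groups that shield the adjacent carbonyl, and a weak amine base without an acyl-transfer catalyst keeps transesterification slow. Benzyl ethers and the benzyl ester are inert under these conditions, and water is excluded so that hydroxycarbonylation to the acid cannot compete.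

Step 7
Reactants: 14 benzyl 3,5-bis(benzyloxy)-4-({3,5-bis(benzyloxy)-4-[(3,4,5-tris(benzyloxy)benzoyl)oxy]benzoyl}oxy)benzoate
Product: 15 4-({3,5-dihydroxy-4-[(3,4,5-trihydroxybenzoyl)oxy]benzoyl}oxy)-3,5-dihydroxybenzoic acid (target)
Conditions: H2 (1 atm), 10% Pd/C, THF, rt; filter through Celite, evaporate below 30 °C
Reagents that add atoms: none
Why: Catalytic hydrogenolysis should cleave the seven benzyl ethers and the benzyl ester as toluene while the two aryl ester links are not reduced, and a neutral aprotic solvent at room temperature avoids para-to-meta acyl migration.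

Compound list
1 | 2-bromoresorcinol (2-bromobenzene-1,3-diol) | Oc1cccc(O)c1Br | starting material
2 | benzyl bromide | BrCc1ccccc1 | starting material
3 | 1,3-bis(benzyloxy)-2-bromobenzene | Brc1c(OCc2ccccc2)cccc1OCc1ccccc1 | intermediate
4 | 2,6-bis(benzyloxy)phenyllithium | [Li]c1c(OCc2ccccc2)cccc1OCc1ccccc1 | intermediate
5 | lithium [2,6-bis(benzyloxy)phenyl]trimethoxyborate | [Li+].CO[B-](OC)(OC)c1c(OCc2ccccc2)cccc1OCc1ccccc1 | intermediate
6 | 2,6-bis(benzyloxy)phenol | Oc1c(OCc2ccccc2)cccc1OCc1ccccc1 | intermediate
7 | 2,6-bis(benzyloxy)-4-iodophenol | Oc1c(OCc2ccccc2)cc(I)cc1OCc1ccccc1 | intermediate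
8 | carbon monoxide | [C-]#[O+] | starting material
9 | benzyl alcohol | OCc1ccccc1 | starting material
10 | benzyl 3,5-bis(benzyloxy)-4-hydroxybenzoate | O=C(OCc1ccccc1)c1cc(OCc2ccccc2)c(O)c(OCc2ccccc2)c1 | intermediate
11 | 3,4,5-tris(benzyloxy)benzoic acid | O=C(O)c1cc(OCc2ccccc2)c(OCc2ccccc2)c(OCc2ccccc2)c1 | starting material
12 | 3,4,5-tris(benzyloxy)benzoyl chloride | O=C(Cl)c1cc(OCc2ccccc2)c(OCc2ccccc2)c(OCc2ccccc2)c1 | intermediate
13 | 2,6-bis(benzyloxy)-4-iodophenyl 3,4,5-tris(benzyloxy)benzoate | O=C(Oc1c(OCc2ccccc2)cc(I)cc1OCc1ccccc1)c1cc(OCc2ccccc2)c(OCc2ccccc2)c(OCc2ccccc2)c1 | intermediate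
14 | benzyl 3,5-bis(benzyloxy)-4-({3,5-bis(benzyloxy)-4-[(3,4,5-tris(benzyloxy)benzoyl)oxy]benzoyl}oxy)benzoate | O=C(OCc1ccccc1)c1cc(OCc2ccccc2)c(OC(=O)c2cc(OCc3ccccc3)c(OC(=O)c3cc(OCc4ccccc4)c(OCc4ccccc4)c(OCc4ccccc4)c3)c(OCc3ccccc3)c2)c(OCc2ccccc2)c1 | intermediate
15 | 4-({3,5-dihydroxy-4-[(3,4,5-trihydroxybenzoyl)oxy]benzoyl}oxy)-3,5-dihydroxybenzoic acid (CNP0121783.0) | O=C(O)c1cc(O)c(OC(=O)c2cc(O)c(OC(=O)c3cc(O)c(O)c(O)c3)c(O)c2)c(O)c1 | target

Total step count: 7. Longest linear sequence: 6 steps (1, 2, 3, 5, 6, 7; the branch through step 4 is equally long).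

Steps most likely to fail

Step 6. The hindered, electron-poor phenoxide of 10 may capture the aroyl palladium too slowly, so that ester scrambling by attack on the existing diaryl ester, or hydrodeiodination, takes over. The fallback separates C–C from C–O bond formation. It sets out from iodide 13: Pd(OAc)2, Xantphos, Et3N and 2,4,6-trichlorophenyl formate (which releases CO and the acidic phenol in the flask) in toluene at room temperature should give the active ester 2,4,6-trichlorophenyl 3,5-bis(benzyloxy)-4-[(3,4,5-tris(benzyloxy)benzoyl)oxy]benzoate F1. Acyl transfer from F1 to phenol 10 (Et3N, catalytic DMAP, THF, rt to 45 °C) would then expel the much better trichlorophenoxide leaving group and come back to the route at 14.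

Step 4. The free hydroxyl of 7 may compete with benzyl alcohol for the aroyl palladium intermediate and lead to oligomeric aryl esters. The fallback sets out from 7 and removes the nucleophilic site first: silylation (TBSCl, imidazole, DMF) would give tert-butyl[2,6-bis(benzyloxy)-4-iodophenoxy]dimethylsilane F2. The same benzyloxycarbonylation (Pd(OAc)2, Xantphos, Et3N, CO 8, benzyl alcohol 9, toluene, 80 °C) would give benzyl 3,5-bis(benzyloxy)-4-(tert-butyldimethylsilyloxy)benzoate F3. Bu4NF buffered with AcOH in THF at 0 °C would then release the phenol and come back to the route at 10.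

Step 2. Proton transfer from a benzylic CH2 group to the aryllithium, or protodeboronation of the electron-rich borate before oxidation, may erode the hydroxylation. The fallback reaches the phenol by ether cleavage instead of C–O bond construction and sets out from benzyl bromide 2. Purchased pyrogallol F4 would be tribenzylated with three equivalents of 2 (K2CO3, DMF, under argon) to 1,2,3-tris(benzyloxy)benzene F5. One equivalent of BCl3 with pentamethylbenzene as cation scavenger (CH2Cl2, −78 °C) should then cleave the central benzyl ether. Its oxygen is twisted out of conjugation by the two neighbours and is the most Lewis basic, as in the known selective dealkylation of the middle ether of pyrogallol triethers. This gives [2,6-bis(benzyloxy)phenoxy]dichloroborane F6, which water hydrolyses on work-up, coming back to the route at 6.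

Further compounds
F1 | step 6 | 2,4,6-trichlorophenyl 3,5-bis(benzyloxy)-4-[(3,4,5-tris(benzyloxy)benzoyl)oxy]benzoate | O=C(Oc1c(Cl)cc(Cl)cc1Cl)c1cc(OCc2ccccc2)c(OC(=O)c2cc(OCc3ccccc3)c(OCc3ccccc3)c(OCc3ccccc3)c2)c(OCc2ccccc2)c1
F2 | step 4 | tert-butyl[2,6-bis(benzyloxy)-4-iodophenoxy]dimethylsilane | CC(C)(C)[Si](C)(C)Oc1c(OCc2ccccc2)cc(I)cc1OCc1ccccc1
F3 | step 4 | benzyl 3,5-bis(benzyloxy)-4-(tert-butyldimethylsilyloxy)benzoate | O=C(OCc1ccccc1)c1cc(OCc2ccccc2)c(O[Si](C)(C)C(C)(C)C)c(OCc2ccccc2)c1
F4 | step 2 | pyrogallol (purchased) | Oc1cccc(O)c1O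
F5 | step 2 | 1,2,3-tris(benzyloxy)benzene | c1ccc(COc2cccc(OCc3ccccc3)c2OCc2ccccc2)cc1
F6 | step 2 | [2,6-bis(benzyloxy)phenoxy]dichloroborane | ClB(Cl)Oc1c(OCc2ccccc2)cccc1OCc1ccccc1
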